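**Retrosynthetic overview**
1. Eriolangin ⇒ (C14–H hydroxylation, C1 CHO → CH2OH) 1,10-seco-aldehyde ⇒ alkoxy-radical scission of C1–C10 in a 1β-hydroxyeudesman-8β,12-olide. Ring A serves only as a stereochemical template and is then cleaved.
2. Lactone (third ring formed): O8–C12 closure once ring B is a chair (8β-OH axial, gauche to C11).
3. Ring B plus temporary ring A (second): transannular C5–C10 closure of a germacr-4-ene 1(10)-epoxide, run as a radical reaction. It sets C5, C10 and the surviving C4.
4. Ten-membered ring (first): C6–C7 closure by allyl-Cr(III) addition to a farnesal-type enal. It sets C6 and C7 from C8.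
5. Chain: geranyl acetate (C1–C6, C9, C10, C14, C15) + Evans glycolate (C7, C8) + tert-butyl acrylate (C11–C13); angelic acid for the ester.

Assumption: the biosynthesis is taken as farnesyl → germacrane (C6–C7) → 1(10)-epoxide → 1β-hydroxyeudesmane (C5–C10) → 8β,12-lactone → C1–C10 cleavage. Germacrane/eudesmane numbering is used throughout.

Step 1
Reactants: 1 geranyl acetate
Product: 2 (2E,6E)-8-hydroxygeranyl acetate
Conditions: SeO2 (10 mol %), t-BuOOH, salicylic acid (cat.), CH2Cl2, rt
Reagents that add atoms: tert-butyl hydroperoxide, CC(C)(C)OO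
Why: Catalytic SeO2 allylic hydroxylation (ene, then [2,3]-shift) attacks the electron-richer distal alkene, because the 2,3-alkene is deactivated by the allylic acetate, and gives only the (E)-CH2OH (future C9); no stereocentre is formed.

Step 2
Reactants: 2 (2E,6E)-8-hydroxygeranyl acetate
Product: 3 (2E,6E)-8-bromogeranyl acetate
Conditions: CBr4, PPh3, CH2Cl2, 0 °C
Reagents that add atoms: carbon tetrabromide, BrC(Br)(Br)Br
Why: The Appel reaction converts the primary allylic alcohol into the bromide by SN2 under neutral conditions, without allylic transposition or loss of alkene geometry, and the acetate survives.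

Step 3
Reactants: 4 (S)-4-benzyl-2-oxazolidinone; 5 benzyloxyacetyl chloride
Product: 6 (S)-4-benzyl-3-(benzyloxyacetyl)-2-oxazolidinone
Conditions: Et3N, DMAP (10 mol %), CH2Cl2, 0 °C → rt
Reagents that add atoms: none
Why: DMAP-catalysed N-acylation of the oxazolidinone with an acid chloride is routine and does not touch the auxiliary stereocentre.

Step 4
Reactants: 6 (S)-4-benzyl-3-(benzyloxyacetyl)-2-oxazolidinone; 3 (2E,6E)-8-bromogeranyl acetate
Product: 8 (S)-4-benzyl-3-[(2R,4E,8E)-10-acetoxy-2-benzyloxy-4,8-dimethyldeca-4,8-dienoyl]-2-oxazolidinone, via sodium Z-enolate 7 (not isolated)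
Conditions: NaHMDS, THF, −78 °C; then 3, Bu4NI (cat.), −78 → −40 °C
Reagents that add atoms: none
Why: In this Evans glycolate alkylation the chelated Z-enolate is shielded on one face by the benzyl group, so the reactive allylic bromide enters from the other face and sets C8 as R (8β-O) with dr typically >95:5, while the acetate is inert at −78 °C.

Step 5
Reactants: 8 alkylated glycolate imide
Product: 9 (2R,4E,8E)-2-benzyloxy-4,8-dimethyldeca-4,8-diene-1,10-diol
Conditions: LiBH4, MeOH, Et2O, 0 °C → rt
Reagents that add atoms: none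
Why: Reductive cleavage of the N-acyloxazolidinone with LiBH4/MeOH gives the C7 carbinol without epimerising C8 and reduces off the C6 acetate in the same operation, so no separate deprotection is needed.

Step 6
Reactants: 9 (2R,4E,8E)-2-benzyloxy-4,8-dimethyldeca-4,8-diene-1,10-diol
Product: 10 (2R,4E,8E)-2-benzyloxy-4,8-dimethyldeca-4,8-dienedial
Conditions: Dess–Martin periodinane (2.4 equiv), CH2Cl2, 0 °C → rt
Reagents that add atoms: none
Why: Dess–Martin oxidation takes both primary alcohols to aldehydes at once under non-basic conditions, so the α-alkoxy aldehyde (C7) keeps its C8 configuration and the C4=C5 enal stays E.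

Step 7
Reactants: 10 (2R,4E,8E)-2-benzyloxy-4,8-dimethyldeca-4,8-dienedial; 11 tert-butyl acrylate
Product: 12 tert-butyl (4R,6E,10E)-4-benzyloxy-3-hydroxy-6,10-dimethyl-2-methylene-12-oxododeca-6,10-dienoate (C7 epimers)
Conditions: 11 (5 equiv), quinuclidine (0.3 equiv), MeOH (0.75 equiv), neat, rt
Reagents that add atoms: none
Why: The Morita–Baylis–Hillman reaction picks the activated α-alkoxy aldehyde over the β,β-disubstituted enal, which is a poor MBH electrophile, and the new C7 carbinol centre is irrelevant because step 8 erases it.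

Step 8
Reactants: 12 Baylis–Hillman adduct
Product: 13 tert-butyl (2Z,4R,6E,10E)-4-benzyloxy-2-(bromomethyl)-6,10-dimethyl-12-oxododeca-2,6,10-trienoate
Conditions: NBS, Me2S, CH2Cl2, 0 °C → rt
Reagents that add atoms: N-bromosuccinimide, O=C1CCC(=O)N1Br
Why: Corey–Kim-type activation of the Baylis–Hillman alcohol followed by SN2' attack of bromide gives the usual (Z)-2-(bromomethyl)enoate under near-neutral conditions that spare the tert-butyl ester, the benzyl ether and the enal.

Step 9
Reactants: 13 bromo-enal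
Product: 15 tert-butyl 8β-benzyloxy-6α-hydroxy-7αH-germacra-1(10)E,4E,11(13)-trien-12-oate, via allylchromium(III) species 14 (not isolated)
Conditions: CrCl2 (8 equiv), THF–DMF, 2 mM (syringe pump), rt; H2O
Reagents that add atoms: none
Why: This intramolecular Nozaki–Hiyama–Kishi allylation, a closure type known for ten-membered germacranolide carbocycles from farnesal-type bromo-enals, reacts through the E-form of the fluxional allylchromium in a chair Zimmerman–Traxler state (6,7-anti: 6α-OH, 7α-H), the C8 centre (H8 held in the alkene plane by A1,3 strain) directs bonding at C7 anti to the C9 chain (7α-H/8β-O), and the tert-butyl ester keeps the C6 alkoxide from lactonising.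

Step 10
Reactants: 15 germacratrienol; 16 angelic acid
Product: 18 tert-butyl 6α-angeloyloxy-8β-benzyloxy-7αH-germacra-1(10)E,4E,11(13)-trien-12-oate, via mixed anhydride 17 (not isolated)
Conditions: 16, 2,4,6-Cl3C6H2COCl, Et3N, PhMe, rt; then 15, 70 °C
Reagents that add atoms: none
Why: DMAP-free Yamaguchi-type mixed-anhydride esterification is the standard way to put an angelate on a hindered secondary alcohol without Z→E leakage to the tiglate, the C6–OH is the only hydroxyl in the molecule, C6 is retained, and 70 °C is below the Cope threshold of germacradienes.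

Step 11
Reactants: 18 germacratriene angelate
Product: 19 tert-butyl 6α-angeloyloxy-8β-benzyloxy-1β,10α-epoxy-7αH-germacra-4E,11(13)-dien-12-oate
Conditions: m-CPBA (1.05 equiv), CH2Cl2, −20 °C
Reagents that add atoms: m-chloroperbenzoic acid, O=C(OO)c1cccc(Cl)c1
Why: Prilezhaev epoxidation selects C1=C10, the only unperturbed electron-rich alkene (C4=C5 bears an allylic ester, the other two are conjugated esters), and peripheral attack on the crown conformer with both ring methyls β gives the 1β,10α-epoxide, as in costunolide-type germacradienes.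

Step 12
Reactants: 19 epoxygermacradiene
Product: 20 tert-butyl 6α-angeloyloxy-8β-benzyloxy-1β-hydroxy-4αH,5αH,7αH-eudesm-11(13)-en-12-oate
Conditions: Cp2TiCl2 (2.5 equiv), Mn, THF; then 19, H2O (40 equiv), rt
Reagents that add atoms: none
Why: RajanBabu–Nugent Ti(III) epoxide opening with transannular radical closure, known for 1(10)-epoxygermacrolides in wet THF, lets the C10 radical attack C5 through the chair–chair array that keeps the C6 ester and C7 side chain equatorial (5α-H, 10β-Me, 1β-OH), the C4 radical then takes H from bulky Cp2Ti(Cl)(OH2) on the α face because the syn-axial C14 methyl blocks the β face (4α-H, 4β-Me), and a radical at C4, unlike a cation, is not captured by the 6α-ester carbonyl.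

Step 13
Reactants: 20 eudesmenoate
Product: 22 6α-angeloyloxy-1β-hydroxy-4αH,5αH-eudesm-11(13)-en-8β,12-olide, via dihydroxy acid 21 (not isolated)
Conditions: BCl3 (4 equiv), CH2Cl2, −78 → −20 °C; aq. work-up, pH 3
Reagents that add atoms: none
Why: BCl3 dealkylation removes the benzyl ether and the tert-butyl ester together, and the freed axial 8β-OH, now gauche to C11 in the ring-B chair, closes spontaneously to the cis-fused α-methylene-γ-lactone (lactonisation with retention at C7 and C8) while the angelate survives the low temperature.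

Step 14
Reactants: 22 1β-hydroxyeudesmanolide
Product: 25 (4S)-6α-angeloyloxy-1-oxo-1,10-seco-eudesma-5(10),11(13)-dien-8β,12-olide, via hypoiodite 23 (not isolated), via tertiary iodide 24 (not isolated)
Conditions: PhI(OAc)2, I2, NaHCO3, CH2Cl2, W lamp, 20 °C
Reagents that add atoms: none
Why: In this Suárez alkoxy-radical β-fragmentation the O1 radical cleaves C1–C10 (tertiary radical formed, 1,3-diaxial Me/Me strain released), iodine transfer gives a tertiary iodide that loses HI in the Saytzeff sense through the axial tertiary H5 to the tetrasubstituted C5=C10 alkene, C1, C5 and C10 stop being stereocentres, and C4, C6, C7 and C8 are untouched.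

Step 15
Reactants: 25 seco-aldehyde
Product: 27 eriolangin, via 14-hydroxy aldehyde 26 (not isolated)
Conditions: SeO2 (0.5 equiv), t-BuOOH, CH2Cl2, 0 °C → rt; then CeCl3·7H2O, NaBH4, MeOH, −78 °C
Reagents that add atoms: tert-butyl hydroperoxide, CC(C)(C)OO
Why: In this SeO2 allylic hydroxylation with a Luche reduction in the same flask, C6–H and C9–H are deactivated by their acyloxy neighbours and C4–H is tertiary and held in the alkene plane by A1,3 strain, so the ene/[2,3] sequence is channelled to the C14 methyl, and NaBH4/CeCl3 at −78 °C then reduces the C1 aldehyde (and any over-oxidised C14 enal) by 1,2-attack faster than it touches the α-methylene lactone or the angelate; no stereocentre is made or disturbed.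

**Compound list**
1 | geranyl acetate | CC(C)=CCC/C(C)=C/COC(C)=O | starting material
2 | (2E,6E)-8-hydroxygeranyl acetate | OC/C(C)=C/CC/C(C)=C/COC(C)=O | intermediate
3 | (2E,6E)-8-bromogeranyl acetate | BrC/C(C)=C/CC/C(C)=C/COC(C)=O | intermediate
4 | (S)-4-benzyl-2-oxazolidinone | O=C1N[C@@H](Cc2ccccc2)CO1 | starting material
5 | benzyloxyacetyl chloride | O=C(Cl)COCc1ccccc1 | starting material
6 | (S)-4-benzyl-3-(benzyloxyacetyl)-2-oxazolidinone | O=C(COCc1ccccc1)N1[C@@H](Cc2ccccc2)COC1=O | intermediate
7 | sodium Z-enolate of 6 (not isolated) | [Na+].[O-]/C(=C\OCc1ccccc1)N1[C@@H](Cc2ccccc2)COC1=O | intermediate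
8 | (S)-4-benzyl-3-[(2R,4E,8E)-10-acetoxy-2-benzyloxy-4,8-dimethyldeca-4,8-dienoyl]-2-oxazolidinone | O=C([C@H](OCc1ccccc1)C/C(C)=C/CC/C(C)=C/COC(C)=O)N1[C@@H](Cc2ccccc2)COC1=O | intermediate
9 | (2R,4E,8E)-2-benzyloxy-4,8-dimethyldeca-4,8-diene-1,10-diol | OC[C@H](OCc1ccccc1)C/C(C)=C/CC/C(C)=C/CO | intermediate
10 | (2R,4E,8E)-2-benzyloxy-4,8-dimethyldeca-4,8-dienedial | O=C[C@H](OCc1ccccc1)C/C(C)=C/CC/C(C)=C/C=O | intermediate
11 | tert-butyl acrylate | C=CC(=O)OC(C)(C)C | starting material
12 | tert-butyl (4R,6E,10E)-4-benzyloxy-3-hydroxy-6,10-dimethyl-2-methylene-12-oxododeca-6,10-dienoate (both C7 epimers) | OC(C(=C)C(=O)OC(C)(C)C)[C@H](OCc1ccccc1)C/C(C)=C/CC/C(C)=C/C=O | intermediate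
13 | tert-butyl (2Z,4R,6E,10E)-4-benzyloxy-2-(bromomethyl)-6,10-dimethyl-12-oxododeca-2,6,10-trienoate | BrC/C(C(=O)OC(C)(C)C)=C\[C@H](OCc1ccccc1)C/C(C)=C/CC/C(C)=C/C=O | intermediate
14 | allylchromium(III) dichloride from 13 (fluxional C7=C11 geometry, not isolated) | Cl[Cr](Cl)CC(C(=O)OC(C)(C)C)=C[C@H](OCc1ccccc1)C/C(C)=C/CC/C(C)=C/C=O | intermediate
15 | tert-butyl 8β-benzyloxy-6α-hydroxy-7αH-germacra-1(10)E,4E,11(13)-trien-12-oate | C=C(C(=O)OC(C)(C)C)[C@@H]1[C@H](OCc2ccccc2)C/C(C)=C/CC/C(C)=C/[C@H]1O | intermediate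
16 | angelic acid, (Z)-2-methylbut-2-enoic acid | C/C=C(/C)C(=O)O | starting material
17 | angelic 2,4,6-trichlorobenzoic anhydride (not isolated) | C/C=C(/C)C(=O)OC(=O)c1c(Cl)cc(Cl)cc1Cl | intermediate
18 | tert-butyl 6α-angeloyloxy-8β-benzyloxy-7αH-germacra-1(10)E,4E,11(13)-trien-12-oate | C=C(C(=O)OC(C)(C)C)[C@@H]1[C@H](OCc2ccccc2)C/C(C)=C/CC/C(C)=C/[C@H]1OC(=O)/C(C)=C\C | intermediate
19 | tert-butyl 6α-angeloyloxy-8β-benzyloxy-1β,10α-epoxy-7αH-germacra-4E,11(13)-dien-12-oate | C=C(C(=O)OC(C)(C)C)[C@@H]1[C@H](OCc2ccccc2)C[C@@]3(C)O[C@@H]3CC/C(C)=C/[C@H]1OC(=O)/C(C)=C\C | intermediate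
20 | tert-butyl 6α-angeloyloxy-8β-benzyloxy-1β-hydroxy-4αH,5αH,7αH-eudesm-11(13)-en-12-oate (4β-Me, 10β-Me, trans-decalin) | C=C(C(=O)OC(C)(C)C)[C@@H]1[C@H](OCc2ccccc2)C[C@@]3(C)[C@H](O)CC[C@H](C)[C@@H]3[C@H]1OC(=O)/C(C)=C\C | intermediate
21 | 6α-angeloyloxy-1β,8β-dihydroxy-4αH,5αH,7αH-eudesm-11(13)-en-12-oic acid (not isolated) | C=C(C(=O)O)[C@@H]1[C@H](O)C[C@@]2(C)[C@H](O)CC[C@H](C)[C@@H]2[C@H]1OC(=O)/C(C)=C\C | intermediate
22 | 6α-angeloyloxy-1β-hydroxy-4αH,5αH-eudesm-11(13)-en-8β,12-olide (cis-lactone) | C=C1C(=O)O[C@@H]2C[C@@]3(C)[C@H](O)CC[C@H](C)[C@@H]3[C@@H](OC(=O)/C(C)=C\C)[C@H]12 | intermediate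
23 | 1β-hypoiodite of 22 (not isolated) | C=C1C(=O)O[C@@H]2C[C@@]3(C)[C@H](OI)CC[C@H](C)[C@@H]3[C@@H](OC(=O)/C(C)=C\C)[C@H]12 | intermediate
24 | 10-iodo-1-oxo-1,10-seco-eudesmanolide (C10 epimers, not isolated) | C=C1C(=O)O[C@@H]2CC(C)(I)[C@H]([C@@H](C)CCC=O)[C@@H](OC(=O)/C(C)=C\C)[C@H]12 | intermediate
25 | (4S)-6α-angeloyloxy-1-oxo-1,10-seco-eudesma-5(10),11(13)-dien-8β,12-olide | C=C1C(=O)O[C@@H]2CC(C)=C([C@@H](C)CCC=O)[C@@H](OC(=O)/C(C)=C\C)[C@H]12 | intermediate
26 | 14-hydroxy derivative of 25 (not isolated) | C=C1C(=O)O[C@@H]2CC(CO)=C([C@@H](C)CCC=O)[C@@H](OC(=O)/C(C)=C\C)[C@H]12 | intermediate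
27 | eriolangin (4S,6S,7R,8R) | C=C1C(=O)O[C@@H]2CC(CO)=C([C@@H](C)CCCO)[C@@H](OC(=O)/C(C)=C\C)[C@H]12 | target

**Step count and risks**

Total step count: 15. Longest linear sequence: 14 (steps 1, 2 and 4–15).

Step 9 is the first risk. It has to close a strained E,E-cyclodecadiene, and the diastereoselectivity rests on the single C8 centre. The fallback removes strain before the closure by reordering epoxidation and cyclisation. It sets out from 13. m-CPBA attacks only the isolated C1=C10 alkene, because the other two alkenes are an enal and an enoate, and gives the epoxy bromo-enal F1. The unwanted epoxide diastereomer is removed by chromatography. CrCl2 closure of this chain, which now has only one E-alkene inside the forming ring, gives the epoxy-germacrenol F2. Mixed-anhydride angeloylation of F2, as in step 10, rejoins the route at 19.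

Step 14 is the second risk. The C–C scission itself is reliable, but loss of HI could also give the Δ9(10) or Δ10(14) alkene, and I2/AcOI may add to the new alkene. The fallback replaces the radical/ionic elimination by an intramolecular hydrogen transfer that can give only one alkene. It sets out from 22. Dess–Martin oxidation gives the 1-oxoeudesmanolide F3. Irradiation at λ ≥ 300 nm in benzene triggers Norrish type I cleavage on the quaternary C10 side. The acyl radical then abstracts H5 through a six-membered transition state. This gives the C1 aldehyde and the C5=C10 alkene directly, and the fallback comes back at 25.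

Step 15 is the third risk, because oxidation at C9 or C4 may compete with C14. The fallback moves the oxygen in by an ene reaction and an allylic transposition instead of direct C–H hydroxylation. It sets out from 25. Singlet oxygen (O2, TPP, hν, CH2Cl2, −20 °C) reacts only with the tetrasubstituted alkene and gives the 5-hydroperoxy-10(14)-ene F4, whose C5 configuration is irrelevant. PPh3 reduces F4 to the tertiary allylic alcohol F5. A catalytic perrhenate 1,3-transposition (Ph3SiOReO3) then moves the hydroxyl to the primary C14 position while restoring the tetrasubstituted C5=C10 alkene, and the fallback comes back at 26. Compound 26 is reduced with NaBH4/CeCl3 as in step 15.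

**Further compounds**
F1 | step 9 | tert-butyl (2Z,4R)-4-benzyloxy-2-(bromomethyl)-6,7-epoxy-6,10-dimethyl-12-oxododeca-2,10E-dienoate (epoxide configured as in 19) | BrC/C(C(=O)OC(C)(C)C)=C\[C@H](OCc1ccccc1)C[C@@]2(C)O[C@@H]2CC/C(C)=C/C=O
F2 | step 9 | tert-butyl 8β-benzyloxy-1β,10α-epoxy-6α-hydroxy-7αH-germacra-4E,11(13)-dien-12-oate | C=C(C(=O)OC(C)(C)C)[C@@H]1[C@H](OCc2ccccc2)C[C@@]3(C)O[C@@H]3CC/C(C)=C/[C@H]1O
F3 | step 14 | 6α-angeloyloxy-1-oxo-4αH,5αH-eudesm-11(13)-en-8β,12-olide | C=C1C(=O)O[C@@H]2C[C@@]3(C)C(=O)CC[C@H](C)[C@@H]3[C@@H](OC(=O)/C(C)=C\C)[C@H]12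
F4 | step 15 | 6α-angeloyloxy-5α-hydroperoxy-1-oxo-1,10-seco-eudesma-10(14),11(13)-dien-8β,12-olide | C=C1C(=O)O[C@@H]2CC(=C)[C@](OO)([C@@H](C)CCC=O)[C@@H](OC(=O)/C(C)=C\C)[C@H]12
F5 | step 15 | 6α-angeloyloxy-5α-hydroxy-1-oxo-1,10-seco-eudesma-10(14),11(13)-dien-8β,12-olide | C=C1C(=O)O[C@@H]2CC(=C)[C@](O)([C@@H](C)CCC=O)[C@@H](OC(=O)/C(C)=C\C)[C@H]12
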